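**Plan**

- Retrosynthesis: the four MOM ethers are removed first, then O1–C2 of ring C is opened (oxa-Michael closure of an o-hydroxyaryl ynone). O1–C8a and C4–C4a are then cut together, giving a ring-A aryne and a ring-B arylpropiolic acid. Last come the prenyl C–C bonds at C8 and C5′ and the two alkyne carbons (C3 from an aldehyde homologation, C4 from CO2).
- Enabling feature: in ring A, C8a and C4a are neighbours that carry O1 and the C4 acyl carbon, the two ends of a carboxylic acid C(O)–O bond. They lie between the C8 prenyl group and the C5 oxygen, and the C5 oxygen fixes the orientation in which a C4a–C8a aryne takes up the acid.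
- Forward order: ring A is made from phloroglucinol as an o-silylaryl triflate (two carbamate-directed ortho-metalations under one N-silyl protection), and ring B from 3-bromo-4,5-dihydroxybenzaldehyde as the propiolic acid. The aryne insertion joins them as an open-chain ynone, ring C closes afterwards by amine-mediated 6-endo cyclisation, and the MOM groups come off last.
- Stereochemistry: the target has no stereocentre and no stereogenic double bond. All selectivity questions are regiochemical (site of metalation, orientation of the insertion, 6-endo versus 5-exo closure).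

Key step: step 10

Remark on the chemistry: the N-TBS carbamate 6 is assumed to survive a strictly non-aqueous work-up, since its N–Si bond is normally cleaved only by aqueous acid; it is carried into step 4 as the crude material.

Remark on the chemistry: ynone 22 is assumed to survive the fluoride medium of step 10 long enough to be isolated. Any portion that has already closed is flavone 24, the product of step 11, and would be carried forward with 22.

"Prenyl" below means 3-methylbut-2-en-1-yl; MOM means methoxymethyl.

**Route**

Step 1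
Reactants: 1 phloroglucinol
Product: 2 3,5-bis(methoxymethoxy)phenol
Conditions: MOMCl (2.1 equiv), i-Pr2NEt (2.5 equiv), DMF, 0 °C → rt; chromatography
Reagents that add atoms: chloromethyl methyl ether, COCCl
Why: Williamson-type O-alkylation with an α-chloro ether; the three hydroxyls are equivalent, so the bis-ether is a single compound that should be separable from the mono- and tris-ethers of this statistical reaction.

Step 2
Reactants: 2 3,5-bis(methoxymethoxy)phenol
Product: 3 3,5-bis(methoxymethoxy)phenyl N-(propan-2-yl)carbamate
Conditions: i-PrNCO (1.3 equiv), Et3N (0.2 equiv), CH2Cl2, rt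
Reagents that add atoms: isopropyl isocyanate, CC(C)N=C=O
Why: Base-catalysed addition of the phenol to the isocyanate (carbamoylation) installs an N-monoalkyl carbamate, which is a strong ortho-directing group and can later be cleaved under mild base.

Step 3
Reactants: 3 3,5-bis(methoxymethoxy)phenyl N-(propan-2-yl)carbamate
Product: 6 3,5-bis(methoxymethoxy)-2-(trimethylsilyl)phenyl N-(tert-butyldimethylsilyl)-N-(propan-2-yl)carbamate, via N-TBS carbamate 4 (not isolated), via aryllithium 5 (not isolated)
Conditions: TBSOTf (1.05 equiv), TMEDA (1.1 equiv), Et2O, 0 °C → rt; n-BuLi (2.2 equiv), TMEDA (2.2 equiv), −78 °C; TMSCl (2.5 equiv), −78 °C → rt; non-aqueous work-up (pentane, filtration under argon, evaporation under high vacuum), crude carried on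
Reagents that add atoms: tert-butyldimethylsilyl trifluoromethanesulfonate, CC(C)(C)[Si](C)(C)OS(=O)(=O)C(F)(F)F; chlorotrimethylsilane, C[Si](C)(C)Cl
Why: Directed ortho-metalation with in-situ N-silylation of the carbamate N–H: one equivalent of n-BuLi neutralises the TMEDA·HOTf formed in the silylation, the rest removes the proton between the carbamate and a MOM ether (two equivalent sites, each activated by the strongest directing group plus a second one), TMSCl traps the aryllithium, and leaving out aqueous acid keeps the N-TBS group in place for the second metalation.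

Step 4
Reactants: 6 3,5-bis(methoxymethoxy)-2-(trimethylsilyl)phenyl N-(tert-butyldimethylsilyl)-N-(propan-2-yl)carbamate; 7 prenyl bromide
Product: 11 3,5-bis(methoxymethoxy)-2-prenyl-6-(trimethylsilyl)phenyl N-(propan-2-yl)carbamate, via aryllithium 8 (not isolated), via arylcopper 9 (not isolated), via N-TBS prenylcarbamate 10 (not isolated)
Conditions: n-BuLi (1.3 equiv), TMEDA (1.3 equiv), Et2O, −78 °C; CuBr·SMe2 (1.3 equiv), THF, −78 °C; 7 (2 equiv), −78 → 0 °C; brief cold aq NaHSO4 work-up
Reagents that add atoms: none
Why: A second directed ortho-metalation of the still N-silylated carbamate at the only position left free next to it (the other is blocked by silicon), transmetalation to the arylcopper and copper-mediated SN2 allylation at the primary carbon of prenyl bromide should give the linear prenyl arene, and the acidic work-up then cleaves the N–Si bond to return the N–H carbamate.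

Step 5
Reactants: 11 3,5-bis(methoxymethoxy)-2-prenyl-6-(trimethylsilyl)phenyl N-(propan-2-yl)carbamate
Product: 13 3,5-bis(methoxymethoxy)-2-prenyl-6-(trimethylsilyl)phenyl trifluoromethanesulfonate, via silylphenol 12 (not isolated)
Conditions: DBU (1.5 equiv), Et2NH (1.2 equiv), MeCN, 40 °C; then PhNTf2 (1.5 equiv), rt
Reagents that add atoms: N-phenylbis(trifluoromethanesulfonimide), O=S(=O)(N(c1ccccc1)S(=O)(=O)C(F)(F)F)C(F)(F)F
Why: E1cB cleavage of the N-monoalkyl carbamate (DBU removes N–H, the phenoxide leaves, diethylamine traps isopropyl isocyanate as a urea) is unimolecular at the carbamate and so indifferent to the two ortho substituents, and the phenoxide is triflated in the same flask, the established way from silyl carbamates to o-silylaryl triflates.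

Step 6
Reactants: 14 3-bromo-4,5-dihydroxybenzaldehyde
Product: 15 3-bromo-4,5-bis(methoxymethoxy)benzaldehyde
Conditions: MOMCl (3 equiv), i-Pr2NEt (4 equiv), CH2Cl2, 0 °C → rt
Reagents that add atoms: chloromethyl methyl ether, COCCl
Why: Williamson-type O-alkylation of both catechol hydroxyls with a hindered amine base; the aldehyde and the aryl bromide are inert.

Step 7
Reactants: 15 3-bromo-4,5-bis(methoxymethoxy)benzaldehyde; 16 tributyl(3-methylbut-2-en-1-yl)stannane
Product: 17 3,4-bis(methoxymethoxy)-5-prenylbenzaldehyde
Conditions: Pd(PPh3)4 (5 mol%), degassed DMF, 100 °C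
Reagents that add atoms: none
Why: Stille coupling of the aryl bromide (oxidative addition eased by the para-formyl group) with the prenylstannane, which transfers the allyl group through its primary carbon and tolerates the free aldehyde and the MOM ethers.

Step 8
Reactants: 17 3,4-bis(methoxymethoxy)-5-prenylbenzaldehyde
Product: 18 5-(2,2-dibromoethenyl)-1,2-bis(methoxymethoxy)-3-prenylbenzene
Conditions: CBr4 (2 equiv), PPh3 (4 equiv), Et3N (4 equiv), CH2Cl2, 0 °C
Reagents that add atoms: carbon tetrabromide, BrC(Br)(Br)Br
Why: First stage of the Corey–Fuchs sequence, a Wittig reaction of the aldehyde with Ph3P=CBr2 made in the flask; triethylamine buffers the medium so that the MOM acetals should not be cleaved.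

Step 9
Reactants: 18 5-(2,2-dibromoethenyl)-1,2-bis(methoxymethoxy)-3-prenylbenzene
Product: 20 3-[3,4-bis(methoxymethoxy)-5-prenylphenyl]prop-2-ynoic acid, via lithium acetylide 19 (not isolated)
Conditions: n-BuLi (2.2 equiv), THF, −78 °C; CO2, −78 → 0 °C; cold dilute HCl to pH 3
Reagents that add atoms: carbon dioxide, O=C=O
Why: Second stage of the Corey–Fuchs sequence: two equivalents of n-BuLi convert the dibromoalkene into the lithium acetylide (bromine–lithium exchange, loss of LiBr with 1,2-shift, deprotonation), which is carboxylated by CO2 at a temperature too low for MOM-directed ring lithiation.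

Step 10
Reactants: 13 3,5-bis(methoxymethoxy)-2-prenyl-6-(trimethylsilyl)phenyl trifluoromethanesulfonate (1.3 equiv); 20 3-[3,4-bis(methoxymethoxy)-5-prenylphenyl]prop-2-ynoic acid
Product: 22 1-[2-hydroxy-4,6-bis(methoxymethoxy)-3-prenylphenyl]-3-[3,4-bis(methoxymethoxy)-5-prenylphenyl]prop-2-yn-1-one, via aryne 21 (not isolated)
Conditions: CsF (4 equiv), THF, 125 °C (sealed tube), stopped when 20 is consumed; cold aq NH4Cl
Reagents that add atoms: none
Why: Fluoride attacks silicon and triflate leaves to give the C4a–C8a aryne; the cesium carboxylate of 20 adds through oxygen to C8a, and the aryl anion developing at C4a attacks the neighbouring ester carbonyl, so the acyl group moves from oxygen to carbon and the C8a phenoxide is released (net aryne sigma-bond insertion into the C(O)–O bond, forming O1–C8a and C4a–C4). The closest known reaction is the fluoride-induced insertion of arynes into the C–O bond of carboxylic acids, arylpropiolic acids included, which gives o-hydroxyaryl ketones. No ring is closed and no stereocentre is formed. The selectivity needed is regiochemical, oxygen at C8a and acyl at C4a: the C5 OMOM group distorts the aryne and stabilises by induction the charge at the adjacent C4a, which directs the nucleophile to the distal carbon C8a, and the C8 prenyl group opposes this only by its bulk. THF is chosen because it offers no acidic hydrogen that could quench the aryl anion before the acyl shift, the side path that would leave the aryl ester.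

Step 11
Reactants: 22 1-[2-hydroxy-4,6-bis(methoxymethoxy)-3-prenylphenyl]-3-[3,4-bis(methoxymethoxy)-5-prenylphenyl]prop-2-yn-1-one
Product: 24 5,7-bis(methoxymethoxy)-2-[3,4-bis(methoxymethoxy)-5-prenylphenyl]-8-prenyl-4H-chromen-4-one, via enaminone 23 (not isolated)
Conditions: Et2NH (5 equiv), EtOH, rt → 70 °C
Reagents that add atoms: none
Why: Conjugate addition of diethylamine to the ynone gives the enaminone, and the C8a phenol then displaces the amine at the β-carbon by addition–elimination (amine-mediated cyclisation of o-hydroxyaryl ynones), which can only deliver the six-membered chromen-4-one and so excludes 5-exo closure to the aurone.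

Step 12
Reactants: 24 5,7-bis(methoxymethoxy)-2-[3,4-bis(methoxymethoxy)-5-prenylphenyl]-8-prenyl-4H-chromen-4-one
Product: 25 epimedokoreanin B
Conditions: aq HCl (3 M), MeOH, 50 °C, short reaction time
Reagents that add atoms: none
Why: Acid-catalysed acetal exchange with methanol (standard MOM ether cleavage) should free all four phenols, and the mild temperature and short time are chosen to spare the two prenyl double bonds.

**Compound list**

1 | phloroglucinol | Oc1cc(O)cc(O)c1 | starting material
2 | 3,5-bis(methoxymethoxy)phenol | COCOc1cc(O)cc(OCOC)c1 | intermediate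
3 | 3,5-bis(methoxymethoxy)phenyl N-(propan-2-yl)carbamate | CC(C)NC(=O)Oc1cc(OCOC)cc(OCOC)c1 | intermediate
4 | 3,5-bis(methoxymethoxy)phenyl N-(tert-butyldimethylsilyl)-N-(propan-2-yl)carbamate | CC(C)N(C(=O)Oc1cc(OCOC)cc(OCOC)c1)[Si](C)(C)C(C)(C)C | intermediate (not isolated)
5 | 2-lithio derivative of 4 | CC(C)N(C(=O)Oc1cc(OCOC)cc(OCOC)c1[Li])[Si](C)(C)C(C)(C)C | intermediate (not isolated)
6 | 3,5-bis(methoxymethoxy)-2-(trimethylsilyl)phenyl N-(tert-butyldimethylsilyl)-N-(propan-2-yl)carbamate | CC(C)N(C(=O)Oc1cc(OCOC)cc(OCOC)c1[Si](C)(C)C)[Si](C)(C)C(C)(C)C | intermediate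
7 | prenyl bromide (1-bromo-3-methylbut-2-ene) | CC(C)=CCBr | starting material
8 | 6-lithio derivative of 6 | CC(C)N(C(=O)Oc1c([Li])c(OCOC)cc(OCOC)c1[Si](C)(C)C)[Si](C)(C)C(C)(C)C | intermediate (not isolated)
9 | arylcopper derived from 8 | CC(C)N(C(=O)Oc1c([Cu])c(OCOC)cc(OCOC)c1[Si](C)(C)C)[Si](C)(C)C(C)(C)C | intermediate (not isolated)
10 | 3,5-bis(methoxymethoxy)-2-prenyl-6-(trimethylsilyl)phenyl N-(tert-butyldimethylsilyl)-N-(propan-2-yl)carbamate | CC(C)=CCc1c(OCOC)cc(OCOC)c([Si](C)(C)C)c1OC(=O)N(C(C)C)[Si](C)(C)C(C)(C)C | intermediate (not isolated)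
11 | 3,5-bis(methoxymethoxy)-2-prenyl-6-(trimethylsilyl)phenyl N-(propan-2-yl)carbamate | CC(C)=CCc1c(OCOC)cc(OCOC)c([Si](C)(C)C)c1OC(=O)NC(C)C | intermediate
12 | 3,5-bis(methoxymethoxy)-2-prenyl-6-(trimethylsilyl)phenol | CC(C)=CCc1c(OCOC)cc(OCOC)c([Si](C)(C)C)c1O | intermediate (not isolated)
13 | 3,5-bis(methoxymethoxy)-2-prenyl-6-(trimethylsilyl)phenyl trifluoromethanesulfonate | CC(C)=CCc1c(OCOC)cc(OCOC)c([Si](C)(C)C)c1OS(=O)(=O)C(F)(F)F | intermediate
14 | 3-bromo-4,5-dihydroxybenzaldehyde | O=Cc1cc(O)c(O)c(Br)c1 | starting material
15 | 3-bromo-4,5-bis(methoxymethoxy)benzaldehyde | COCOc1cc(C=O)cc(Br)c1OCOC | intermediate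
16 | tributyl(3-methylbut-2-en-1-yl)stannane | CCCC[Sn](CCCC)(CCCC)CC=C(C)C | starting material
17 | 3,4-bis(methoxymethoxy)-5-prenylbenzaldehyde | CC(C)=CCc1cc(C=O)cc(OCOC)c1OCOC | intermediate
18 | 5-(2,2-dibromoethenyl)-1,2-bis(methoxymethoxy)-3-prenylbenzene | CC(C)=CCc1cc(C=C(Br)Br)cc(OCOC)c1OCOC | intermediate
19 | lithium [3,4-bis(methoxymethoxy)-5-prenylphenyl]acetylide | CC(C)=CCc1cc(C#C[Li])cc(OCOC)c1OCOC | intermediate (not isolated)
20 | 3-[3,4-bis(methoxymethoxy)-5-prenylphenyl]prop-2-ynoic acid | CC(C)=CCc1cc(C#CC(=O)O)cc(OCOC)c1OCOC | intermediate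
21 | 3,5-bis(methoxymethoxy)-6-prenylbenzyne (C4a–C8a aryne of ring A) | CC(C)=CCC1=C(OCOC)C=C(OCOC)C#C1 | intermediate (not isolated)
22 | 1-[2-hydroxy-4,6-bis(methoxymethoxy)-3-prenylphenyl]-3-[3,4-bis(methoxymethoxy)-5-prenylphenyl]prop-2-yn-1-one | CC(C)=CCc1cc(C#CC(=O)c2c(OCOC)cc(OCOC)c(CC=C(C)C)c2O)cc(OCOC)c1OCOC | intermediate
23 | (E)-3-(diethylamino)-1-[2-hydroxy-4,6-bis(methoxymethoxy)-3-prenylphenyl]-3-[3,4-bis(methoxymethoxy)-5-prenylphenyl]prop-2-en-1-one | CCN(CC)/C(c1cc(CC=C(C)C)c(OCOC)c(OCOC)c1)=C/C(=O)c1c(O)c(CC=C(C)C)c(OCOC)cc1OCOC | intermediate (not isolated)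
24 | 5,7-bis(methoxymethoxy)-2-[3,4-bis(methoxymethoxy)-5-prenylphenyl]-8-prenyl-4H-chromen-4-one | CC(C)=CCc1cc(-c2cc(=O)c3c(OCOC)cc(OCOC)c(CC=C(C)C)c3o2)cc(OCOC)c1OCOC | intermediate
25 | epimedokoreanin B (5,7-dihydroxy-2-(3,4-dihydroxy-5-prenylphenyl)-8-prenyl-4H-chromen-4-one) | CC(C)=CCc1cc(-c2cc(=O)c3c(O)cc(O)c(CC=C(C)C)c3o2)cc(O)c1O | target

**Count and risks**

Total steps: 12. Longest linear sequence: 8 steps (steps 1–5 and 10–12, from phloroglucinol); the ring-B branch contributes steps 6–9.

Steps most likely to fail:

1. Step 10. The aryl anion may be protonated before the acyl shift, leaving the aryl ester. The propiolate may lose CO2 at the temperature needed. The product phenoxide may close in the fluoride medium without control, possibly by the 5-exo course. The fallback sets out from 13 and 18 and comes back at 22. Aryne 21 would be generated from 13 with CsF in DMF as solvent, where it inserts into the formyl C=O bond of DMF with the same orientation (oxygen at C8a) to give 6-[(dimethylamino)methylidene]-3,5-bis(methoxymethoxy)-2-prenylcyclohexa-2,4-dien-1-one F1, which is not isolated. Aqueous work-up hydrolyses it to 2-hydroxy-4,6-bis(methoxymethoxy)-3-prenylbenzaldehyde F2. After deprotonation of its phenol with one equivalent of LiHMDS, F2 is added at −78 °C to lithium acetylide 19, made from 18 as in step 9, to give racemic 1-[2-hydroxy-4,6-bis(methoxymethoxy)-3-prenylphenyl]-3-[3,4-bis(methoxymethoxy)-5-prenylphenyl]prop-2-yn-1-ol F3. Oxidation with MnO2 in CH2Cl2 then gives ynone 22 under neutral conditions. This fallback does not answer a wrong orientation of addition to the aryne, which both routes rely on the C5 oxygen to prevent.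

2. Step 4. Four things may go wrong:
   - Metalation may occur between the two MOM ethers instead of next to the carbamate.
   - The carbamoyl group may shift from oxygen to carbon (anionic ortho-Fries) while the mixture warms for the allylation.
   - The arylcopper may attack the tertiary end of prenyl bromide.
   - Adventitious hydrolysis of the N–Si bond of 6 before metalation would expose the N–H and let the base expel the phenoxide.

   The fallback sets out from 6 and comes back at 11, and answers the second and third of these. Aryllithium 8, generated as in step 4, would be quenched at −78 °C with iodine to give 2-iodo-3,5-bis(methoxymethoxy)-6-(trimethylsilyl)phenyl N-(tert-butyldimethylsilyl)-N-(propan-2-yl)carbamate F4, which is not isolated. Cold aqueous NaHSO4 work-up gives 2-iodo-3,5-bis(methoxymethoxy)-6-(trimethylsilyl)phenyl N-(propan-2-yl)carbamate F5. Stille coupling of F5 with stannane 16 (Pd(PPh3)4, DMF, 90 °C) then installs the linear prenyl group and gives 11.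

3. Step 12. Under protic acid the freed 7- and 4′-hydroxyl groups may add to the neighbouring prenyl double bonds (chroman formation), or the double bonds may be hydrated. The fallback sets out from 24 and comes back at 25. Treatment of 24 with excess TMSOTf and 2,2′-bipyridyl in CH2Cl2 at 0 °C exchanges the aryl MOM ethers for silyl ethers without a free Brønsted acid, giving 5,7-bis(trimethylsilyloxy)-2-[3,4-bis(trimethylsilyloxy)-5-prenylphenyl]-8-prenyl-4H-chromen-4-one F6. Addition of water hydrolyses F6 to 25.

**Further compounds**

F1 | step 10 | 6-[(dimethylamino)methylidene]-3,5-bis(methoxymethoxy)-2-prenylcyclohexa-2,4-dien-1-one (not isolated) | CN(C)C=C1C(=O)C(CC=C(C)C)=C(OCOC)C=C1OCOC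
F2 | step 10 | 2-hydroxy-4,6-bis(methoxymethoxy)-3-prenylbenzaldehyde | CC(C)=CCc1c(OCOC)cc(OCOC)c(C=O)c1O
F3 | step 10 | 1-[2-hydroxy-4,6-bis(methoxymethoxy)-3-prenylphenyl]-3-[3,4-bis(methoxymethoxy)-5-prenylphenyl]prop-2-yn-1-ol (racemic) | CC(C)=CCc1cc(C#CC(O)c2c(OCOC)cc(OCOC)c(CC=C(C)C)c2O)cc(OCOC)c1OCOC
F4 | step 4 | 2-iodo-3,5-bis(methoxymethoxy)-6-(trimethylsilyl)phenyl N-(tert-butyldimethylsilyl)-N-(propan-2-yl)carbamate (not isolated) | CC(C)N(C(=O)Oc1c(I)c(OCOC)cc(OCOC)c1[Si](C)(C)C)[Si](C)(C)C(C)(C)C
F5 | step 4 | 2-iodo-3,5-bis(methoxymethoxy)-6-(trimethylsilyl)phenyl N-(propan-2-yl)carbamate | CC(C)NC(=O)Oc1c(I)c(OCOC)cc(OCOC)c1[Si](C)(C)C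
F6 | step 12 | 5,7-bis(trimethylsilyloxy)-2-[3,4-bis(trimethylsilyloxy)-5-prenylphenyl]-8-prenyl-4H-chromen-4-one | CC(C)=CCc1cc(-c2cc(=O)c3c(O[Si](C)(C)C)cc(O[Si](C)(C)C)c(CC=C(C)C)c3o2)cc(O[Si](C)(C)C)c1O[Si](C)(C)C
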